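Readings and results are calculated with made-up constants; the scatter is artificial.

The easy step is that a share needs no rate constant: J over J plus D, the selectivity, takes two readings from one sample.

| flask | G | remark | time |
|---|---|---|---|
| ochre | 0.34 M | run made earlier |  |
| grey | 0.75 M | run made earlier |  |
| flask | 0.50 M |  | 3.0 h |

| run | time / h | J / % | D / % | G / % |
|---|---|---|---|---|
| ochre | 0.250 | 18 | 12 | 48 |
| ochre | 0.500 | 28 | 12 | 27 |
| ochre | 1.33 | 37 | 17 | 14 |
| ochre | 3.00 | 41 | 21 | 13 |
| grey | 0.417 | 25 | 10 | 30 |
| grey | 1.00 | 29 | 15 | 14 |
| grey | 2.00 | 29 | 16 | 11 |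
| grey | 3.00 | 33 | 19 | 9 |

(each reading ± 1.5 percentage points)

- share of J in J plus D at 80 s
- share of J in J plus D at 15 min
- share of J in J plus D at 3.0 h



Before taking a number I ask what it hangs on. The charge comes first: at 3.00 h the ochre run reads 66.1 % and the grey run, with twice the charge, 63.5 %, and that gap of 2.7 percentage points is smaller than its own scatter of 2.8 points. Time comes next: the ochre share climbs from 60.0 % to 70.0 % and then falls back, but that first share alone carries 3.6 points of scatter. So I read the scatter as the thing to beat, and I take J and D as two first-order exits from G, whose ratio stays put. The 8 J readings add to 240 % and the D readings to 122 %, which gives the pooled share, summed J over summed J plus D, of 66.3 %, good to 0.87 points. I commit to that value at each asked time in the flask.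

The forecast gives 52 %, 62 % and 65 %, the earliest value “though this is poorly fixed”, and at 80 s it stands below my share. The flask gives 67.4 % at 80 s, 67.3 % at 15 min and 66.6 % at 3.0 h.

    G ⇌ D (K = 2.30, k = 1.50 × 10⁻⁴ s⁻¹)
    2 G → E (k = 2.90 × 10⁻⁴ L mol⁻¹ s⁻¹)
    G ⇌ J (K = 4.40, k = 3.10 × 10⁻⁴ s⁻¹)
    G ⇌ X (K = 1.20, k = 2.90 × 10⁻⁴ s⁻¹)

At 0.270 h the forward step from G to J alone gives G a half-life of 0.62 h, against 1.3 h for the forward step from G to D alone. At the start their forward rates stand at 2.1 to one, and the two forward constants in the equations above give J a share of 67.4 % of what these two steps take from G then, beside 67.4 % in the flask at 80 s. My pooled share lies 0.30 points under the flask at 3.0 h. The neighbour flask, charged with 0.12 M of G, below either run, holds 22.2 % of D at 3.00 h, and the pooled share turns that D into 43.7 % of J, where it holds 44.3 %.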